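**Retrosynthetic overview**
- Target 20 ⇐ cis-isoflavan-4-ol 18: the C4–OH is removed through a p-quinone methide that is trapped by hydride; 18 ⇐ isoflavone 16 by two hydride transfers with dynamic kinetic resolution, which sets C3 as R.
- 16 ⇐ 2-hydroxyisoflavanone 15 (dehydration) ⇐ α-formyl ketone 14 ⇐ epoxide 13: a 1,2-shift in the epoxide of the fully prenylated chalcone 12 puts ring B on C3, and ring C closes by lactolisation.
- 12 ⇐ ring-A ketone 5 (prenyl already in place) + ring-B aldehyde 10 (chromene already in place).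
- 10 ⇐ o-prenylphenol 9 by dehydrogenative cyclisation (o-quinone methide, oxa-6π).
- Ring order: both benzene rings are bought; the dimethylpyran ring is closed first (step 5), then ring C (step 7).

Assumption: the single stereocentre of the SMILES is C3 of the chroman and is R; reagents that contribute atoms are numbered as starting materials.

**Route**

Step 1
Reactants: 1 2′,4′-dihydroxyacetophenone; 2 2-methylbut-3-en-2-ol
Product: 3 1-[2,4-dihydroxy-5-(3-methylbut-2-en-1-yl)phenyl]ethan-1-one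
Conditions: BF3·OEt2 (0.5 equiv), dioxane, rt, 12 h; chromatography
Reagents that add atoms: 2-methylbut-3-en-2-ol, CC(C)(O)C=C
Why: Friedel–Crafts prenylation in which BF3 ionises the tertiary allylic alcohol to the dimethylallyl cation, which attacks through its primary terminus at C5 (ortho to 4-OH, para to 2-OH, less hindered than C3); the yield is modest (3-prenyl isomer and chromans are separated) but it is one step from bulk chemicals.

Step 2
Reactants: 3 1-[2,4-dihydroxy-5-(3-methylbut-2-en-1-yl)phenyl]ethan-1-one; 4 chloromethyl methyl ether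
Product: 5 1-[2,4-bis(methoxymethoxy)-5-(3-methylbut-2-en-1-yl)phenyl]ethan-1-one
Conditions: NaH (2.3 equiv), MOMCl (2.5 equiv), DMF, 0 °C → rt
Reagents that add atoms: chloromethyl methyl ether, COCCl
Why: Williamson-type O-alkylation (MOM protection) of both phenoxides, NaH being needed for the chelated 2-OH, which must be masked so that the later alkaline peroxide step epoxidises instead of giving a flavonol.

Step 3
Reactants: 6 2,4-dihydroxybenzaldehyde; 7 prenyl bromide
Product: 8 2,4-dihydroxy-3-(3-methylbut-2-en-1-yl)benzaldehyde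
Conditions: 10% aq. KOH, prenyl bromide (1.0 equiv), 0 °C → rt; chromatography
Reagents that add atoms: prenyl bromide, CC(C)=CCBr
Why: nuclear C-alkylation of the ambident resorcinolate in water, where hydrogen bonding to the oxygens suppresses O-alkylation and the carbon flanked by both phenoxide oxygens (C3) is the most nucleophilic; low-yielding but a one-step entry.

Step 4
Reactants: 8 2,4-dihydroxy-3-(3-methylbut-2-en-1-yl)benzaldehyde; 4 chloromethyl methyl ether
Product: 9 2-hydroxy-4-(methoxymethoxy)-3-(3-methylbut-2-en-1-yl)benzaldehyde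
Conditions: MOMCl (1.05 equiv), iPr2NEt (1.2 equiv), CH2Cl2, 0 °C
Reagents that add atoms: chloromethyl methyl ether, COCCl
Why: regioselective O-alkylation (MOM protection) of the more acidic, non-chelated 4-OH, leaving the aldehyde-bonded 2-OH as the only oxygen that can later close the pyran ring.

Step 5
Reactants: 9 2-hydroxy-4-(methoxymethoxy)-3-(3-methylbut-2-en-1-yl)benzaldehyde
Product: 10 5-(methoxymethoxy)-2,2-dimethyl-2H-chromene-8-carbaldehyde
Conditions: DDQ (1.2 equiv), toluene, 80 °C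
Reagents that add atoms: none
Why: DDQ dehydrogenative cyclisation, in which hydride abstraction from the benzylic/allylic CH2 of the o-prenylphenol gives an o-quinone methide that closes by oxa-6π electrocyclisation onto the only free phenol oxygen, the laboratory counterpart of the biosynthetic prenyl → dimethylchromene cyclisation.

Step 6
Reactants: 5 1-[2,4-bis(methoxymethoxy)-5-(3-methylbut-2-en-1-yl)phenyl]ethan-1-one; 10 5-(methoxymethoxy)-2,2-dimethyl-2H-chromene-8-carbaldehyde; 11 hydrogen peroxide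
Product: 13 rac-trans-[2,4-bis(methoxymethoxy)-5-(3-methylbut-2-en-1-yl)phenyl]{3-[5-(methoxymethoxy)-2,2-dimethyl-2H-chromen-8-yl]oxiran-2-yl}methanone, via chalcone 12 (not isolated)
Conditions: KOH, MeOH/THF, rt, 36 h; then 30% H2O2, 0 °C → rt; basic work-up, crude epoxide used at once
Reagents that add atoms: hydrogen peroxide, OO
Why: Claisen–Schmidt aldol condensation gives the E-chalcone and Weitz–Scheffer nucleophilic epoxidation by HOO⁻ then attacks only the electron-poor enone double bond, leaving the electron-rich prenyl and chromene alkenes untouched; the racemic trans-epoxide centres are erased in the next step.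

Step 7
Reactants: 13 rac-trans-[2,4-bis(methoxymethoxy)-5-(3-methylbut-2-en-1-yl)phenyl]{3-[5-(methoxymethoxy)-2,2-dimethyl-2H-chromen-8-yl]oxiran-2-yl}methanone
Product: 16 7-hydroxy-3-(5-hydroxy-2,2-dimethyl-2H-chromen-8-yl)-6-(3-methylbut-2-en-1-yl)-4H-chromen-4-one, via α-formyl ketone 14 (not isolated), via 2-hydroxyisoflavanone 15 (not isolated)
Conditions: BF3·OEt2 (0.3 equiv), CH2Cl2, −40 → 0 °C, 20 min; then MeOH, conc. HCl (to ca. 1 M), 45 °C, 2 h
Reagents that add atoms: none
Why: Lewis-acid opening of the epoxide at the benzylic carbon (cation stabilised by the 2,4-dioxygenated aryl) triggers a 1,2-aroyl shift (House–Meinwald rearrangement of a chalcone epoxide) that leaves ring B on the carbon α to the ketone as the biosynthetic aryl migration does, after which acid methanolysis removes the three MOM groups, the 2′-OH closes onto the formyl group to the 2-hydroxyisoflavanone and this dehydrates to the isoflavone.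

Step 8
Reactants: 16 7-hydroxy-3-(5-hydroxy-2,2-dimethyl-2H-chromen-8-yl)-6-(3-methylbut-2-en-1-yl)-4H-chromen-4-one
Product: 18 (3R,4R)-3-(5-hydroxy-2,2-dimethyl-2H-chromen-8-yl)-6-(3-methylbut-2-en-1-yl)chromane-4,7-diol, via isoflavanone 17 (not isolated)
Conditions: RuCl[(R,R)-TsDPEN](p-cymene) (2 mol%), HCO2H/Et3N (5:2), EtOAc, 40 °C, 24 h
Reagents that add atoms: none
Why: Noyori–Ikariya asymmetric transfer hydrogenation, in which Ru–H conjugate reduction gives the rapidly enolising isoflavanone and dynamic kinetic resolution then reduces only the (3R)-ketone from the face anti to the aryl group to the cis-(3R,4R) alcohol; the (R,R) ligand is chosen by analogy with 4-chromanone → (R)-chroman-4-ol, and the isolated alkenes are inert to the Ru hydride.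

Step 9
Reactants: 18 (3R,4R)-3-(5-hydroxy-2,2-dimethyl-2H-chromen-8-yl)-6-(3-methylbut-2-en-1-yl)chromane-4,7-diol
Product: 20 (3R)-3-(5-hydroxy-2,2-dimethyl-2H-chromen-8-yl)-6-(3-methylbut-2-en-1-yl)chroman-7-ol, via quinone methide 19 (not isolated)
Conditions: NaBH4 (10 equiv), 1 M aq. NaOH/dioxane (1:1), 90 °C, Ar
Reagents that add atoms: none
Why: base-induced 1,6-elimination of hydroxide from the 7-phenoxide gives a p-quinone methide (stabilised as a vinylogous ester by O1) that borohydride reduces at C4 as it forms (quinone-methide reduction of a p-hydroxybenzyl alcohol, the chemistry of pterocarpan reductase); no cation is formed and C3 is not touched, so the 3R centre is retained.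

**Compound list**
1 | 2′,4′-dihydroxyacetophenone | CC(=O)c1ccc(O)cc1O | starting material
2 | 2-methylbut-3-en-2-ol | CC(C)(O)C=C | starting material
3 | 1-[2,4-dihydroxy-5-(3-methylbut-2-en-1-yl)phenyl]ethan-1-one | CC(=O)c1cc(CC=C(C)C)c(O)cc1O | intermediate
4 | chloromethyl methyl ether (MOMCl) | COCCl | starting material
5 | 1-[2,4-bis(methoxymethoxy)-5-(3-methylbut-2-en-1-yl)phenyl]ethan-1-one | CC(=O)c1cc(CC=C(C)C)c(OCOC)cc1OCOC | intermediate
6 | 2,4-dihydroxybenzaldehyde | O=Cc1ccc(O)cc1O | starting material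
7 | prenyl bromide (1-bromo-3-methylbut-2-ene) | CC(C)=CCBr | starting material
8 | 2,4-dihydroxy-3-(3-methylbut-2-en-1-yl)benzaldehyde | O=Cc1ccc(O)c(CC=C(C)C)c1O | intermediate
9 | 2-hydroxy-4-(methoxymethoxy)-3-(3-methylbut-2-en-1-yl)benzaldehyde | O=Cc1ccc(OCOC)c(CC=C(C)C)c1O | intermediate
10 | 5-(methoxymethoxy)-2,2-dimethyl-2H-chromene-8-carbaldehyde | O=Cc1ccc(OCOC)c2C=CC(C)(C)Oc12 | intermediate
11 | hydrogen peroxide | OO | starting material
12 | (E)-1-[2,4-bis(methoxymethoxy)-5-(3-methylbut-2-en-1-yl)phenyl]-3-[5-(methoxymethoxy)-2,2-dimethyl-2H-chromen-8-yl]prop-2-en-1-one (chalcone) | CC(C)=CCc1cc(C(=O)/C=C/c2ccc(OCOC)c3C=CC(C)(C)Oc23)c(OCOC)cc1OCOC | intermediate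
13 | rac-trans-(2R*,3S*)-[2,4-bis(methoxymethoxy)-5-(3-methylbut-2-en-1-yl)phenyl]{3-[5-(methoxymethoxy)-2,2-dimethyl-2H-chromen-8-yl]oxiran-2-yl}methanone (racemate, one enantiomer drawn) | CC(C)=CCc1cc(C(=O)[C@H]2O[C@@H]2c3ccc(OCOC)c4C=CC(C)(C)Oc34)c(OCOC)cc1OCOC | intermediate
14 | 3-[2,4-bis(methoxymethoxy)-5-(3-methylbut-2-en-1-yl)phenyl]-2-[5-(methoxymethoxy)-2,2-dimethyl-2H-chromen-8-yl]-3-oxopropanal (α-formyl ketone, racemic/enolised) | CC(C)=CCc1cc(C(=O)C(C=O)c2ccc(OCOC)c3C=CC(C)(C)Oc23)c(OCOC)cc1OCOC | intermediate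
15 | 2,7-dihydroxy-3-(5-hydroxy-2,2-dimethyl-2H-chromen-8-yl)-6-(3-methylbut-2-en-1-yl)chroman-4-one (2-hydroxyisoflavanone, diastereomer mixture) | CC(C)=CCc1cc2c(cc1O)OC(O)C(c1ccc(O)c3C=CC(C)(C)Oc13)C2=O | intermediate
16 | 7-hydroxy-3-(5-hydroxy-2,2-dimethyl-2H-chromen-8-yl)-6-(3-methylbut-2-en-1-yl)-4H-chromen-4-one (isoflavone) | CC(C)=CCc1cc2c(cc1O)occ(-c1ccc(O)c3C=CC(C)(C)Oc13)c2=O | intermediate
17 | 7-hydroxy-3-(5-hydroxy-2,2-dimethyl-2H-chromen-8-yl)-6-(3-methylbut-2-en-1-yl)chroman-4-one (isoflavanone, C3 epimerising) | CC(C)=CCc1cc2c(cc1O)OCC(c1ccc(O)c3C=CC(C)(C)Oc13)C2=O | intermediate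
18 | (3R,4R)-3-(5-hydroxy-2,2-dimethyl-2H-chromen-8-yl)-6-(3-methylbut-2-en-1-yl)chromane-4,7-diol (cis) | CC(C)=CCc1cc2c(cc1O)OC[C@@H](c1ccc(O)c3C=CC(C)(C)Oc13)[C@H]2O | intermediate
19 | (3R)-3-(5-hydroxy-2,2-dimethyl-2H-chromen-8-yl)-6-(3-methylbut-2-en-1-yl)-2,3-dihydro-7H-chromen-7-one (p-quinone methide) | CC(C)=CCC1=CC2=C[C@H](c3ccc(O)c4C=CC(C)(C)Oc34)COC2=CC1=O | intermediate
20 | (3R)-3-(5-hydroxy-2,2-dimethyl-2H-chromen-8-yl)-6-(3-methylbut-2-en-1-yl)chroman-7-ol | CC(C)=CCc1cc2c(cc1O)OC[C@@H](c1ccc(O)c3c1OC(C)(C)C=C3)C2 | target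

**Step count**
Total: 9 steps. Longest linear sequence: 7 steps (6 → 8 → 9 → 10 → 13 → 16 → 18 → 20, steps 3–9).

**Three steps most likely to fail**

Step 7 (epoxide 1,2-shift and cyclodehydration). The 2′-OMOM oxygen may capture the benzylic cation and give the 3-hydroxyflavanone, or the Lewis acid may damage the chromene. The fallback sets out from aldehyde 10 and ketone 5, rejoins at 14, and puts ring B on the α-carbon by cross-coupling instead of by rearrangement. Aldehyde 10 is taken through a Dakin-type Baeyer–Villiger oxidation (30% H2O2, cat. (PhSe)2, CH2Cl2; then K2CO3, MeOH) to 5-(methoxymethoxy)-2,2-dimethyl-2H-chromen-8-ol F1. This is converted (Tf2O, pyridine, CH2Cl2, 0 °C) into 5-(methoxymethoxy)-2,2-dimethyl-2H-chromen-8-yl trifluoromethanesulfonate F2. Pd-catalysed α-arylation of ketone 5 with F2 (Pd(OAc)2, XPhos, K3PO4, toluene, 80 °C) gives the deoxybenzoin 1-[2,4-bis(methoxymethoxy)-5-(3-methylbut-2-en-1-yl)phenyl]-2-[5-(methoxymethoxy)-2,2-dimethyl-2H-chromen-8-yl]ethan-1-one F3. Claisen formylation (HCO2Et, NaH, THF) then delivers 14, which re-enters the route at the HCl/MeOH stage of step 7.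

Step 8 (transfer hydrogenation of the free bis-phenol). The phenols may slow the conjugate reduction or erode the selectivity. The fallback sets out from 16, rejoins at 18, and reduces a neutral bis-silyl ether instead. Isoflavone 16 is silylated (TBSCl, imidazole, DMF) to 7-[(tert-butyldimethylsilyl)oxy]-3-{5-[(tert-butyldimethylsilyl)oxy]-2,2-dimethyl-2H-chromen-8-yl}-6-(3-methylbut-2-en-1-yl)-4H-chromen-4-one F4. This is reduced with the same (R,R)-Ru catalyst and HCO2H/Et3N to (3R,4R)-7-[(tert-butyldimethylsilyl)oxy]-3-{5-[(tert-butyldimethylsilyl)oxy]-2,2-dimethyl-2H-chromen-8-yl}-6-(3-methylbut-2-en-1-yl)chroman-4-ol F5. Buffered desilylation (TBAF, AcOH, THF, 0 °C) gives 18.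

Step 9 (thermal hydroxide expulsion and hydride capture). The quinone methide may form too slowly at 90 °C, or tautomerise to the isoflav-3-ene before it is reduced. The fallback sets out from 18, rejoins at 20, and replaces hydroxide by a triggered leaving group. Per-acetylation (Ac2O, pyridine, cat. DMAP) gives (3R,4R)-3-(5-acetoxy-2,2-dimethyl-2H-chromen-8-yl)-6-(3-methylbut-2-en-1-yl)chromane-4,7-diyl diacetate F6. Treatment with NaBH4 and aq. NaOH in THF at 0 °C → rt cleaves the aryl acetates; the freed 7-phenoxide expels the C4 acetate at low temperature in the presence of excess hydride, giving 20 directly.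

**Further compounds**
F1 | step 7 | 5-(methoxymethoxy)-2,2-dimethyl-2H-chromen-8-ol | Oc1ccc(OCOC)c2C=CC(C)(C)Oc12
F2 | step 7 | 5-(methoxymethoxy)-2,2-dimethyl-2H-chromen-8-yl trifluoromethanesulfonate | FC(F)(F)S(=O)(=O)Oc1ccc(OCOC)c2C=CC(C)(C)Oc12
F3 | step 7 | 1-[2,4-bis(methoxymethoxy)-5-(3-methylbut-2-en-1-yl)phenyl]-2-[5-(methoxymethoxy)-2,2-dimethyl-2H-chromen-8-yl]ethan-1-one | CC(C)=CCc1cc(C(=O)Cc2ccc(OCOC)c3C=CC(C)(C)Oc23)c(OCOC)cc1OCOC
F4 | step 8 | 7-[(tert-butyldimethylsilyl)oxy]-3-{5-[(tert-butyldimethylsilyl)oxy]-2,2-dimethyl-2H-chromen-8-yl}-6-(3-methylbut-2-en-1-yl)-4H-chromen-4-one | CC(C)=CCc1cc2c(cc1O[Si](C)(C)C(C)(C)C)occ(-c1ccc(O[Si](C)(C)C(C)(C)C)c3C=CC(C)(C)Oc13)c2=O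
F5 | step 8 | (3R,4R)-7-[(tert-butyldimethylsilyl)oxy]-3-{5-[(tert-butyldimethylsilyl)oxy]-2,2-dimethyl-2H-chromen-8-yl}-6-(3-methylbut-2-en-1-yl)chroman-4-ol | CC(C)=CCc1cc2c(cc1O[Si](C)(C)C(C)(C)C)OC[C@@H](c1ccc(O[Si](C)(C)C(C)(C)C)c3C=CC(C)(C)Oc13)[C@H]2O
F6 | step 9 | (3R,4R)-3-(5-acetoxy-2,2-dimethyl-2H-chromen-8-yl)-6-(3-methylbut-2-en-1-yl)chromane-4,7-diyl diacetate | CC(C)=CCc1cc2c(cc1OC(C)=O)OC[C@@H](c1ccc(OC(C)=O)c3C=CC(C)(C)Oc13)[C@H]2OC(C)=O
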